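**Assumptions:** Sideritiflavone (5,3',4'-trihydroxy-6,7,8-trimethoxyflavone, C18H16O8) has no stereocentres, so there is no enantiomer to control; the only stereo-element in the route is the transient (E)-alkene of the chalcone. Compound 1 is taken as a catalogue chemical (CAS 3162-28-5, recalled from memory and not checked); if it cannot be bought, it is made from 3,4,5-trimethoxyphenol as described in the fallbacks.

## Retrosynthetic overview

1. The target comes from the fully protected flavone 4 by one Lewis-acid step that cleaves the chelated 5-OMe and both B-ring benzyl ethers.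
2. The pyranone C-ring (the only ring formed) comes from oxidative cyclisation of 2'-hydroxychalcone 3, forming the O1–C2 bond and the C2=C3 double bond.
3. Chalcone 3 comes from Claisen–Schmidt condensation of acetophenone 1 (whole A-ring, all four methoxy groups in place) with aldehyde 2 (B-ring, catechol masked as benzyl ethers).
4. The A and B rings are bought intact, and no stereocentres are created.

## Forward route

**Step 1**
Reactants: 1, 2'-hydroxy-3',4',5',6'-tetramethoxyacetophenone; 2, 3,4-bis(benzyloxy)benzaldehyde
Product: 3, (E)-3-[3,4-bis(benzyloxy)phenyl]-1-(2-hydroxy-3,4,5,6-tetramethoxyphenyl)prop-2-en-1-one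
Conditions: 50% aq. KOH, EtOH, rt, 24–48 h; then cold 2 M HCl to pH ~3
Reagents that add atoms: none (both partners are numbered reactants; water is lost)
Why: Claisen–Schmidt aldol condensation. The methyl ketone enolate adds to the non-enolisable aldehyde and E1cB dehydration gives the conjugated (E)-enone; aryl methyl and benzyl ethers are inert to aqueous base, and any flavanone formed by reversible oxa-Michael closure is carried into step 2, where it is also oxidised to 4.

**Step 2**
Reactants: 3, the (E)-2'-hydroxychalcone
Product: 4, 2-[3,4-bis(benzyloxy)phenyl]-5,6,7,8-tetramethoxy-4H-chromen-4-one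
Conditions: I2 (10 mol%), DMSO, 120–130 °C, 2–4 h; aq. Na2S2O3 work-up
Reagents that add atoms: none (net loss of 2 H)
Why: I2/DMSO oxidative cyclisation. The 2'-OH undergoes intramolecular oxa-Michael addition, α-iodination and HI elimination give the flavone, and DMSO reoxidises HI to I2; benzyl and methyl ethers tolerate catalytic iodine, and the alkene geometry becomes irrelevant once the ring is aromatised.

**Step 3**
Reactants: 4, the dibenzyl tetramethoxyflavone
Product: 5, sideritiflavone, 2-(3,4-dihydroxyphenyl)-5-hydroxy-6,7,8-trimethoxy-4H-chromen-4-one
Conditions: BCl3 (1 M in CH2Cl2, 6–8 equiv), pentamethylbenzene (6 equiv), CH2Cl2, −78 → 0 °C, 1–2 h; quench with MeOH then 1 M HCl, rt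
Reagents that add atoms: none (one CH3 and two benzyl groups are removed; H comes from work-up)
Why: Chelation-directed Lewis-acid dealkylation. BCl3 bound to the C4 carbonyl forms a six-membered chelate that cleaves only the peri 5-OMe, and it also cleaves both aryl benzyl ethers, with pentamethylbenzene trapping the benzyl cation to prevent C-benzylation. The non-chelated 6-, 7- and 8-OMe groups survive at ≤0 °C, and the borate esters hydrolyse on work-up.

## Compound list

1 | 2'-hydroxy-3',4',5',6'-tetramethoxyacetophenone | CC(=O)c1c(O)c(OC)c(OC)c(OC)c1OC | starting material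
2 | 3,4-bis(benzyloxy)benzaldehyde | O=Cc1ccc(OCc2ccccc2)c(OCc2ccccc2)c1 | starting material
3 | (E)-3-[3,4-bis(benzyloxy)phenyl]-1-(2-hydroxy-3,4,5,6-tetramethoxyphenyl)prop-2-en-1-one | COc1c(OC)c(OC)c(C(=O)/C=C/c2ccc(OCc3ccccc3)c(OCc3ccccc3)c2)c(O)c1OC | intermediate
4 | 2-[3,4-bis(benzyloxy)phenyl]-5,6,7,8-tetramethoxy-4H-chromen-4-one | COc1c(OC)c(OC)c2c(=O)cc(-c3ccc(OCc4ccccc4)c(OCc4ccccc4)c3)oc2c1OC | intermediate
5 | sideritiflavone (5,3',4'-trihydroxy-6,7,8-trimethoxyflavone) | COc1c(OC)c(O)c2c(=O)cc(-c3ccc(O)c(O)c3)oc2c1OC | target

## Summary

Total step count: 3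
Longest linear sequence: 3 steps (1 + 2 → 3 → 4 → 5)

Steps most likely to fail, with fallbacks:

1. **Step 3 (one-pot 5-O-demethylation and double debenzylation).** The risks are over-demethylation at C6 or incomplete cleavage. Fallback: separate the two events with orthogonal chemistry. First remove the benzyl groups by hydrogenolysis (H2, Pd/C, EtOAc/MeOH) to give 3',4'-dihydroxy-5,6,7,8-tetramethoxyflavone. Then cleave only the 5-OMe with AlCl3 in MeCN, or with conc. HCl/EtOH at reflux.

2. **Step 2 (I2/DMSO oxidative cyclisation).** The risks are partial debenzylation or demethylation by HI, or stalling at the flavanone. Fallback: build the C-ring by the Baker–Venkataraman route instead. O-acylate 1 with 3,4-bis(benzyloxy)benzoyl chloride, rearrange with KOH/pyridine to the 1,3-diketone, and cyclodehydrate with H2SO4/AcOH. This needs no oxidation step.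

3. **Step 1 (Claisen–Schmidt on the hindered, di-ortho-substituted acetophenone, and sourcing of 1).** The risks are slow or incomplete condensation and Cannizzaro loss of aldehyde. Fallback: replace the aldol with a direct Claisen-type C-acylation. Treat 1 with LiHMDS (3–4 equiv, THF, −78 °C) to form the dianion, add 3,4-bis(benzyloxy)benzoyl chloride to get the β-diketone, and close to 4 with acid. If 1 cannot be purchased, make it from 3,4,5-trimethoxyphenol in three steps:
   - BF3·OEt2/AcOH ortho-acetylation to 2'-hydroxy-4',5',6'-trimethoxyacetophenone.
   - Bromination at C3'.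
   - CuBr/NaOMe methoxylation.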